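Structural features

The target is an isoflavan quinone: a chroman (aromatic ring A fused to the dihydropyran ring C) whose C3 is bonded to C1' of a 2,3-dimethoxy-1,4-benzoquinone (ring B). Ring A carries oxygen on four neighbouring carbons (O1 on C8a, methoxy on C8, a free hydroxyl on C7, methoxy on C6) and one hydrogen at C5. Ring B has carbonyls at C2' and C5', methoxy groups at C3' and C4' and a hydrogen at C6'. The only stereocentre is C3, of (S) configuration, lying between the methylenes C2 (oxygen-bound) and C4 (benzylic), so no stereocentre stands next to another and nothing in the molecule can relay chirality to it. The fragile parts are the quinone (reducible, sensitive to base and nucleophiles), the oxidisable 7-hydroxy-6,8-dimethoxyaryl unit, and the C3 hydrogen, which is lost easily whenever C2 or C4 becomes cationic or carbonyl-like. The real difficulty is twofold: absolute control of an isolated aryl-bearing tertiary centre, and the placement and differentiation of seven oxygen substituents on two rings, with one hydroxyl free and ring B at the quinone level. The key step exploits the fact that O1–C8a–C4a–C4, with the C7 oxygen para to C4a, is a masked ortho-quinone methide, while C2–C3 with ring B on C3 corresponds to a β-aryl alkene carrying a donor atom on C2. Joining the two in a [4+2] sense forms C3–C4 and O1–C2, closes ring C and creates C3.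

Logic of the disconnections

27 to 25. The two quinone carbonyls and the C7 hydroxyl are traced back to three O–benzyl bonds (through 26). Quinone and free phenol tolerate neither the acid of the key step nor phosphines or hydride, so they are unmasked last. The gain is that every earlier intermediate is a robust polyether. The forward step must spare the non-benzylic O1–C2 bond during hydrogenolysis, and the oxidant must distinguish a hydroquinone from a monophenol.

25 to 24. The O1–C2 bond is cut. Closing ring C at the primary carbon C2 by SN2 displacement leaves every bond to C3 untouched. The gain is an open-chain phenol–alcohol whose stereocentre is insulated by two methylenes. The forward Mitsunobu step must alkylate only the phenol oxygen, which the acidity difference between the two hydroxyls secures.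

24 to 22. C2 is returned to the aldehyde oxidation level and its C–N bond restored (through 23). Direct silane reduction of the N,O-acetal is avoided on purpose: a Lewis acid is expected to break the endocyclic C2–O1 bond (phenoxide being the better leaving group), and hydride would then give a ring-opened carbamate. Hydrolysis is indifferent to which C2–heteroatom bond ionises, since both paths converge on 23. The forward step demands that capture of the cation by the aqueous medium, and of the open aldehyde by hydride, be faster than proton loss from C3.

22 to 8 + 20. The key cut removes C3–C4 and O1–C2 together (through 21). It divides the molecule at its only stereocentre into two arenes of similar size, and the forward [4+2] addition creates C3 under catalyst control. The demands are mild generation of 21 from 8, face selection on 20 and retention of its (E) geometry.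

8 to 7 to 6. The C4a–C4 bond is cut after raising C4 to the aldehyde level. In 6 only one position ortho to the hydroxyl is free, so chelation-controlled formylation can give only 7, and reduction gives 8. The demand is that 8, which ionises easily, be made under neutral conditions and used fresh.

6 to 3 to 2 to 1. The C8a–O bond is traced to a C–Br bond (through 4 and 5), and the bromide to 2, whose reactive positions are the two equivalent ones para to a terminal methoxy group. The benzyl group on the central oxygen comes from 1, whose hydroxyl is the future C7 hydroxyl. The gain is that the whole oxygen pattern of ring A comes from a cheap phenol. The demand is bromination para to methoxy, not para to the twisted benzyloxy group.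

20 to 17. The N–C2 bond is cut (through 18 and 19). An acyl azide rearrangement places nitrogen on the alkene with retention of geometry, and capture by an alcohol leaves the N–H that the catalyst needs. The demand is that the acid-sensitive enecarbamate be handled without acid.

17 to 14 + 15. The C2=C3 bond is cut (through 16). Condensation and decarboxylation give the (E) acid, so the alkene geometry needs no separate control.

14 to 12. The C1'–CHO bond is cut (through 13). 12 is symmetric with two equivalent free positions, so electrophilic formylation raises no regiochemical question. The demand is substitution on an activated but crowded ring without loss of benzyl groups.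

12 to 10 to 9. Two O–benzyl bonds are cut (through 11), and the para oxygen of 10 is traced to oxidation of 9, which already holds both methoxy groups and one oxygen in the right places.

Other disconnections considered

Alternative 1: The cut runs through C3–C1' and C4–C4a, with C2 added afterwards. In the forward sense the ring B aryllithium A3 (bromination of 12, then lithium–bromine exchange) adds to vinylboronic acid pinacol ester A4 to give an ate complex. With Pd(OAc)2, a chiral ferrocenyl bisphosphine and KOTf, the ring A aryl bromide A2 (from 6 by ortho-bromination and MOM protection) adds oxidatively, and the arylpalladium species triggers a 1,2-shift of ring B from boron to carbon to give the (S) benzylic boronate A1. Matteson homologation (C2 inserted into the C–B bond with retention), oxidation and MOM cleavage would lead to 24 and into steps 13 and 14.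
- In favour: it is highly convergent, and the stereocentre is born on boron, after which every operation is stereospecific and never places a cation or carbonyl next to C3. On configurational security after the key step it is the better plan.
- Against: the migrating aryl group has an ortho benzyloxy group and the electrophile is an electron-rich ortho-alkoxy bromide, so both ate-complex migration and oxidative addition are at the demanding edge of the method, and enantioselectivity there is hard to predict. Five steps follow the coupling instead of three.
- Comparison: the total step count is about equal (fourteen), but the longest linear sequence would be about eleven rather than nine, and the plan needs several strictly anhydrous organometallic operations. The chosen plan uses the innate polarity of ring A instead of two pre-installed halides.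

Alternative 2: The cut runs through C3–C1' and the bond between C4 and the C2' oxygen. In the forward sense a titanium TADDOLate made from TiCl4, Ti(OCHMe2)4 and a TADDOL diol activates quinone 10. C3 of 7-(benzyloxy)-6,8-dimethoxy-2H-chromene A6 (two steps from 6 by propargylation and Claisen cyclisation) attacks the quinone carbon, and the adjacent quinone oxygen closes on the C4 benzylic cation to give the cis-fused pterocarpan A5. Hydrogenolysis of the benzylic C4–O bond and of the C7 benzyl ether, followed by air oxidation, would give 27.
- In favour: ring B needs no protecting groups and arrives at the right oxidation level, and the route would need about eight steps in all. On step and protecting-group economy it is clearly the better plan.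
- Equal: it relies on the same electronic feature of ring A, stabilisation of positive charge at C4 by the C7 oxygen.
- Against: 10 is a doubly deactivated acceptor, since both carbonyls are vinylogous esters. The chiral Lewis acid is typically needed in stoichiometric amounts or more. Partition between [3+2], [2+2] and [5+2] modes depends delicately on the Lewis acid. TiCl4 may cleave the benzyl ether, and the level of asymmetric induction for this quinone is an open question.
- Comparison: the chosen plan is longer but rests on a catalytic, hydrogen-bond-organised step with a predictable regiochemical outcome.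

Alternative 3: The cut runs through C4a–C8a and C7–C8, so that ring A is built de novo. In the forward sense the furan–ynone A8 is heated; the 4-methoxyfuran adds across the tethered alkynyl ether ketone, and the oxygen bridge opens towards the methoxy-stabilised cation to give the 8-acetyl-7-hydroxy-6-methoxy isoflavan A7.
- In favour: the substitution pattern of ring A is fixed by connectivity and not by electrophilic substitution, and the step is thermal and catalyst-free. Because no bond to C3 is made or broken, it is the equal of the chosen plan for the safety of C3 during the key step.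
- Against: the key step does not create the stereocentre, so a separate asymmetric synthesis of A8 is needed. A8 combines an acid-labile 3-alkoxyfuran with a push–pull alkynyl ether ketone that is hard to make and to keep. The C8 acetyl group is at the wrong oxidation level and needs phenol protection, Baeyer–Villiger oxidation, ester cleavage and methylation before the end game.
- Comparison: the route would exceed the chosen one by well over five steps, while the chosen plan buys the ring A oxygen pattern from 1 in five steps.

Key step: step 11

Assumption: the (R) antipode of the phosphoric acid is taken to deliver the (2R,3S) adduct 22 (whose C3 has the same spatial arrangement as the (3S) centre of 27); if the facial sense were opposite, the (S) acid would be used with no other change.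

Step 1
Reactants: 1 2,6-dimethoxyphenol
Product: 2 2-(benzyloxy)-1,3-dimethoxybenzene
Conditions: BnBr, K2CO3, DMF, 60 °C
Reagents that add atoms: benzyl bromide BrCc1ccccc1
Why: Williamson etherification of the hindered but acidic phenol; the benzyl group marks the oxygen that becomes the free C7 hydroxyl and is removed only in the last step.

Step 2
Reactants: 2 2-(benzyloxy)-1,3-dimethoxybenzene
Product: 3 2-(benzyloxy)-4-bromo-1,3-dimethoxybenzene
Conditions: NBS (1.0 equiv), MeCN, 0 °C to rt, dark
Reagents that add atoms: N-bromosuccinimide O=C1CCC(=O)N1Br
Why: Electrophilic aromatic bromination; in 1,2,3-trialkoxybenzenes the flanked central alkoxy group is twisted out of conjugation, so substitution should go para to a terminal methoxy group and not para to the benzyloxy group.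

Step 3
Reactants: 3 2-(benzyloxy)-4-bromo-1,3-dimethoxybenzene
Product: 6 3-(benzyloxy)-2,4-dimethoxyphenol, via aryllithium 4 (not isolated), via lithium aryltrimethoxyborate 5 (not isolated)
Conditions: n-BuLi, THF, −78 °C; B(OMe)3, −78 °C to rt; then H2O2, NaOH (aq), 0 °C to rt; acidify
Reagents that add atoms: hydrogen peroxide OO
Why: Lithium–bromine exchange, borylation and oxidation of the C–B bond convert the bromide into the phenol oxygen that becomes O1; at −78 °C exchange is much faster than deprotonation of the benzyl ether.

Step 4
Reactants: 6 3-(benzyloxy)-2,4-dimethoxyphenol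
Product: 7 4-(benzyloxy)-2-hydroxy-3,5-dimethoxybenzaldehyde
Conditions: MgCl2, Et3N, (CH2O)n, MeCN, reflux
Reagents that add atoms: paraformaldehyde (as formaldehyde) C=O
Why: Magnesium-mediated ortho-formylation (Casnati–Skattebøl reaction): the magnesium phenoxide delivers formaldehyde to the only free ortho position, and a second formaldehyde accepts hydride to give the aldehyde.

Step 5
Reactants: 7 4-(benzyloxy)-2-hydroxy-3,5-dimethoxybenzaldehyde
Product: 8 5-(benzyloxy)-2-(hydroxymethyl)-4,6-dimethoxyphenol
Conditions: NaBH4, THF/MeOH, 0 °C; NH4Cl (aq) quench; used fresh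
Reagents that add atoms: none
Why: Borohydride reduction of the aldehyde; the quench is kept near neutral because this electron-rich salicyl alcohol ionises readily to the quinone methide.

Step 6
Reactants: 9 2,3-dimethoxyphenol
Product: 10 2,3-dimethoxycyclohexa-2,5-diene-1,4-dione
Conditions: K2[ON(SO3)2] (2.2 equiv), KH2PO4, H2O/acetone, 0 °C to rt
Reagents that add atoms: potassium nitrosodisulfonate [K+].[K+].[O]N(S(=O)(=O)[O-])S(=O)(=O)[O-]
Why: Teuber oxidation: two equivalents of the nitrosodisulfonate radical convert a phenol with a free para position into the para-quinone, which installs the fourth contiguous oxygen of ring B.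

Step 7
Reactants: 10 2,3-dimethoxycyclohexa-2,5-diene-1,4-dione
Product: 12 1,4-bis(benzyloxy)-2,3-dimethoxybenzene, via hydroquinone 11 (not isolated)
Conditions: Na2S2O4, EtOAc/H2O, rt; organic phase concentrated under Ar; then BnBr, K2CO3, DMF, 60 °C
Reagents that add atoms: benzyl bromide BrCc1ccccc1
Why: Dithionite reduction of the quinone followed by double Williamson etherification; telescoping avoids handling the air-sensitive hydroquinone.

Step 8
Reactants: 12 1,4-bis(benzyloxy)-2,3-dimethoxybenzene
Product: 14 2,5-bis(benzyloxy)-3,4-dimethoxybenzaldehyde, via iminium salt 13 (not isolated)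
Conditions: POCl3, DMF, 70 °C; then H2O, NaOAc, rt
Reagents that add atoms: N,N-dimethylformamide CN(C)C=O; water O
Why: Vilsmeier–Haack formylation of an electron-rich arene; the two free positions of 12 are equivalent by symmetry, so only one aldehyde can form.

Step 9
Reactants: 14 2,5-bis(benzyloxy)-3,4-dimethoxybenzaldehyde; 15 malonic acid
Product: 17 (2E)-3-[2,5-bis(benzyloxy)-3,4-dimethoxyphenyl]prop-2-enoic acid, via arylidenemalonic acid 16 (not isolated)
Conditions: pyridine, piperidine (cat.), 95 °C
Reagents that add atoms: none
Why: Knoevenagel–Doebner condensation; decarboxylation of the arylidenemalonic acid in pyridine gives the (E)-cinnamic acid.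

Step 10
Reactants: 17 (2E)-3-[2,5-bis(benzyloxy)-3,4-dimethoxyphenyl]prop-2-enoic acid
Product: 20 benzyl N-{(E)-2-[2,5-bis(benzyloxy)-3,4-dimethoxyphenyl]ethenyl}carbamate, via acyl azide 18 (not isolated), via vinyl isocyanate 19 (not isolated)
Conditions: DPPA, Et3N, toluene, 0 °C to rt; then 85 °C; then BnOH, 85 °C; chromatography on Et3N-treated silica
Reagents that add atoms: diphenylphosphoryl azide [N-]=[N+]=NP(=O)(Oc1ccccc1)Oc1ccccc1; benzyl alcohol OCc1ccccc1
Why: Curtius rearrangement of the cinnamoyl azide to the vinyl isocyanate with retention of alkene geometry, then addition of benzyl alcohol; this is the standard entry to (E)-β-aryl enecarbamates with a free N–H.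

Step 11
Reactants: 8 5-(benzyloxy)-2-(hydroxymethyl)-4,6-dimethoxyphenol; 20 benzyl N-{(E)-2-[2,5-bis(benzyloxy)-3,4-dimethoxyphenyl]ethenyl}carbamate
Product: 22 benzyl N-[(2R,3S)-7-(benzyloxy)-3-[2,5-bis(benzyloxy)-3,4-dimethoxyphenyl]-6,8-dimethoxy-3,4-dihydro-2H-chromen-2-yl]carbamate, via ortho-quinone methide 21 (not isolated)
Conditions: (R)-TRIP [(R)-3,3'-bis(2,4,6-triisopropylphenyl)-1,1'-binaphthyl-2,2'-diyl hydrogen phosphate] (10 mol %), 3 Å MS, toluene, 0 °C to rt; 8 (1.3 equiv) added over 6 h
Reagents that add atoms: none
Why: The phosphoric acid protonates the benzylic hydroxyl of 8 and, helped by the C7 benzyloxy group para to C4a, water is lost to give 21, which stays hydrogen-bonded to the catalyst through its carbonyl oxygen while the phosphoryl oxygen binds the carbamate N–H of 20. Within this assembly the nucleophilic β-carbon of 20 (future C3) adds to the methylene terminus C4 and the quinone methide oxygen closes on the developing N-acyliminium carbon C2, a concerted but asynchronous inverse-electron-demand oxa-[4+2] cycloaddition. The closest known reaction type is the chiral phosphoric acid catalysed [4+2] addition of ortho-quinone methides, generated in situ from ortho-hydroxybenzyl alcohols, to enamides and enecarbamates to give 2-amidochromans. Ring C closes suprafacially, with O1=C8a–C4a=C4 as the four-atom partner and C2=C3 as the two-atom partner; in the stepwise limit O1–C2 forms by 6-exo-trig capture of the iminium. C3 is set by the catalyst, whose 3,3'-aryl groups shield one face of the hydrogen-bonded enecarbamate so that C4 is delivered to the face leading to (3S). C2 is set relative to C3 by the (E) geometry of 20, which the suprafacial addition conserves as the 2,3-trans (2R) arrangement; this centre is erased in step 12. The step needs regioselectivity (polarity matching joins the nucleophilic β-carbon to the electrophilic C4), chemoselectivity for 20 over self-condensation of 21 (secured by slow addition of 8 and by ring A having no free nucleophilic position other than C5) and retention of the (E) geometry (secured by low temperature and low acid loading).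

Step 12
Reactants: 22 benzyl N-[(2R,3S)-7-(benzyloxy)-3-[2,5-bis(benzyloxy)-3,4-dimethoxyphenyl]-6,8-dimethoxy-3,4-dihydro-2H-chromen-2-yl]carbamate
Product: 24 (2S)-2-[2,5-bis(benzyloxy)-3,4-dimethoxyphenyl]-3-[4-(benzyloxy)-2-hydroxy-3,5-dimethoxyphenyl]propan-1-ol, via lactol 23 (not isolated)
Conditions: 1 M HCl (aq), THF, 0 °C to rt; NaHCO3 to pH 7; then NaBH4, MeOH, 0 °C
Reagents that add atoms: water O
Why: Acid hydrolysis of an N-acyl N,O-acetal: whichever C2–heteroatom bond ionises, water intercepts the cation and benzyl carbamate is lost to give lactol 23, whose ring-opened aldehyde form is reduced by NaBH4 (lactol reduction). C3 is not a reacting centre, and at 0 °C capture by water and by hydride should outrun loss of the C3 proton.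

Step 13
Reactants: 24 (2S)-2-[2,5-bis(benzyloxy)-3,4-dimethoxyphenyl]-3-[4-(benzyloxy)-2-hydroxy-3,5-dimethoxyphenyl]propan-1-ol
Product: 25 (3S)-7-(benzyloxy)-3-[2,5-bis(benzyloxy)-3,4-dimethoxyphenyl]-6,8-dimethoxy-3,4-dihydro-2H-chromene
Conditions: PPh3, DIAD, THF, 0 °C to rt
Reagents that add atoms: none
Why: Intramolecular Mitsunobu etherification: the phenol displaces the activated primary alcohol in a 6-exo-tet SN2 closure that re-forms O1–C2 without touching any bond to C3.

Step 14
Reactants: 25 (3S)-7-(benzyloxy)-3-[2,5-bis(benzyloxy)-3,4-dimethoxyphenyl]-6,8-dimethoxy-3,4-dihydro-2H-chromene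
Product: 27 5-[(3S)-7-hydroxy-6,8-dimethoxy-3,4-dihydro-2H-chromen-3-yl]-2,3-dimethoxycyclohexa-2,5-diene-1,4-dione, via hydroquinone 26 (not isolated)
Conditions: H2 (1 atm), 10% Pd/C, EtOAc/MeOH, rt; filter under Ar; then air, SiO2, rt
Reagents that add atoms: none
Why: Hydrogenolysis of the three benzyl ethers, then autoxidation of the electron-rich 2,3-dimethoxyhydroquinone to the quinone. The monophenol of ring A should not be oxidised by air under neutral conditions, and O1–C2 is not benzylic, so ring C and C3 survive.

Compound list

1 | 2,6-dimethoxyphenol | COc1cccc(OC)c1O | starting material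
2 | 2-(benzyloxy)-1,3-dimethoxybenzene | COc1cccc(OC)c1OCc1ccccc1 | intermediate
3 | 2-(benzyloxy)-4-bromo-1,3-dimethoxybenzene | COc1ccc(Br)c(OC)c1OCc1ccccc1 | intermediate
4 | [3-(benzyloxy)-2,4-dimethoxyphenyl]lithium (formed in the flask) | [Li]c1ccc(OC)c(OCc2ccccc2)c1OC | intermediate
5 | lithium [3-(benzyloxy)-2,4-dimethoxyphenyl]trimethoxyborate (formed in the flask) | [Li+].CO[B-](OC)(OC)c1ccc(OC)c(OCc2ccccc2)c1OC | intermediate
6 | 3-(benzyloxy)-2,4-dimethoxyphenol | COc1ccc(O)c(OC)c1OCc1ccccc1 | intermediate
7 | 4-(benzyloxy)-2-hydroxy-3,5-dimethoxybenzaldehyde | COc1cc(C=O)c(O)c(OC)c1OCc1ccccc1 | intermediate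
8 | 5-(benzyloxy)-2-(hydroxymethyl)-4,6-dimethoxyphenol | OCc1cc(OC)c(OCc2ccccc2)c(OC)c1O | intermediate
9 | 2,3-dimethoxyphenol | COc1cccc(O)c1OC | starting material
10 | 2,3-dimethoxycyclohexa-2,5-diene-1,4-dione | COC1=C(OC)C(=O)C=CC1=O | intermediate
11 | 2,3-dimethoxybenzene-1,4-diol (formed in the flask) | COc1c(O)ccc(O)c1OC | intermediate
12 | 1,4-bis(benzyloxy)-2,3-dimethoxybenzene | COc1c(OCc2ccccc2)ccc(OCc2ccccc2)c1OC | intermediate
13 | N-{[2,5-bis(benzyloxy)-3,4-dimethoxyphenyl]methylidene}-N-methylmethanaminium dichlorophosphate (formed in the flask) | C[N+](C)=Cc1cc(OCc2ccccc2)c(OC)c(OC)c1OCc1ccccc1.[O-]P(=O)(Cl)Cl | intermediate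
14 | 2,5-bis(benzyloxy)-3,4-dimethoxybenzaldehyde | COc1c(OC)c(OCc2ccccc2)c(C=O)cc1OCc1ccccc1 | intermediate
15 | malonic acid (propanedioic acid) | OC(=O)CC(O)=O | starting material
16 | 2-{[2,5-bis(benzyloxy)-3,4-dimethoxyphenyl]methylidene}propanedioic acid (formed in the flask) | COc1c(OC)c(OCc2ccccc2)c(C=C(C(O)=O)C(O)=O)cc1OCc1ccccc1 | intermediate
17 | (2E)-3-[2,5-bis(benzyloxy)-3,4-dimethoxyphenyl]prop-2-enoic acid | COc1c(OC)c(OCc2ccccc2)c(/C=C/C(O)=O)cc1OCc1ccccc1 | intermediate
18 | (2E)-3-[2,5-bis(benzyloxy)-3,4-dimethoxyphenyl]prop-2-enoyl azide (formed in the flask) | COc1c(OC)c(OCc2ccccc2)c(/C=C/C(=O)N=[N+]=[N-])cc1OCc1ccccc1 | intermediate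
19 | 1,4-bis(benzyloxy)-5-[(E)-2-isocyanatoethenyl]-2,3-dimethoxybenzene (formed in the flask) | COc1c(OC)c(OCc2ccccc2)c(/C=C/N=C=O)cc1OCc1ccccc1 | intermediate
20 | benzyl N-{(E)-2-[2,5-bis(benzyloxy)-3,4-dimethoxyphenyl]ethenyl}carbamate | O=C(OCc1ccccc1)N/C=C/c1cc(OCc2ccccc2)c(OC)c(OC)c1OCc1ccccc1 | intermediate
21 | 3-(benzyloxy)-2,4-dimethoxy-6-methylidenecyclohexa-2,4-dien-1-one (formed in the flask) | C=C1C=C(OC)C(OCc2ccccc2)=C(OC)C1=O | intermediate
22 | benzyl N-[(2R,3S)-7-(benzyloxy)-3-[2,5-bis(benzyloxy)-3,4-dimethoxyphenyl]-6,8-dimethoxy-3,4-dihydro-2H-chromen-2-yl]carbamate (2,3-trans) | O=C(OCc1ccccc1)N[C@@H]1Oc2c(OC)c(OCc3ccccc3)c(OC)cc2C[C@H]1c1cc(OCc2ccccc2)c(OC)c(OC)c1OCc1ccccc1 | intermediate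
23 | (3S)-7-(benzyloxy)-3-[2,5-bis(benzyloxy)-3,4-dimethoxyphenyl]-6,8-dimethoxy-3,4-dihydro-2H-chromen-2-ol (both C2 epimers; formed in the flask) | OC1Oc2c(OC)c(OCc3ccccc3)c(OC)cc2C[C@H]1c1cc(OCc2ccccc2)c(OC)c(OC)c1OCc1ccccc1 | intermediate
24 | (2S)-2-[2,5-bis(benzyloxy)-3,4-dimethoxyphenyl]-3-[4-(benzyloxy)-2-hydroxy-3,5-dimethoxyphenyl]propan-1-ol | OC[C@@H](Cc1cc(OC)c(OCc2ccccc2)c(OC)c1O)c1cc(OCc2ccccc2)c(OC)c(OC)c1OCc1ccccc1 | intermediate
25 | (3S)-7-(benzyloxy)-3-[2,5-bis(benzyloxy)-3,4-dimethoxyphenyl]-6,8-dimethoxy-3,4-dihydro-2H-chromene | COc1c(OC)c(OCc2ccccc2)c([C@H]3COc4c(cc(OC)c(OCc5ccccc5)c4OC)C3)cc1OCc1ccccc1 | intermediate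
26 | 5-[(3S)-7-hydroxy-6,8-dimethoxy-3,4-dihydro-2H-chromen-3-yl]-2,3-dimethoxybenzene-1,4-diol (formed in the flask) | COc1c(OC)c(O)c([C@H]2COc3c(cc(OC)c(O)c3OC)C2)cc1O | intermediate
27 | 5-[(3S)-7-hydroxy-6,8-dimethoxy-3,4-dihydro-2H-chromen-3-yl]-2,3-dimethoxycyclohexa-2,5-diene-1,4-dione (CNP0121136.1) | COC1=C(OC)C(=O)C([C@H]2COc3c(cc(OC)c(O)c3OC)C2)=CC1=O | target

Total step count: 14. Longest linear sequence: 9 steps (steps 1 to 5 or steps 6 to 10, then steps 11 to 14).

Steps least certain to work

Step 11 (key step). The most likely failure is insufficient enantiofacial discrimination at the enecarbamate β-carbon, because the quinone methide terminus is an unsubstituted methylene that gives the catalyst pocket little to grip and the ortho benzyloxy group twists ring B. The second risk is oligomerisation of the quinone methide if it accumulates. The fallback moves stereocontrol from the cycloaddition to a hydrogenation. It sets out from 22 of whatever enantiomeric purity (made, if need be, with diphenyl phosphate as an achiral acid). Brief warming with TsOH in toluene should eliminate benzyl carbamate to give the cyclic enol ether 7-(benzyloxy)-3-[2,5-bis(benzyloxy)-3,4-dimethoxyphenyl]-6,8-dimethoxy-4H-chromene F1. Asymmetric hydrogenation of this trisubstituted alkene with a cationic iridium phosphine–oxazoline complex, [Ir(cod)(L*)][B(C6H3(CF3)2)4], under H2 in CH2Cl2 leaves benzyl ethers untouched and should give 25. The fallback comes back to the route at 25 and skips steps 12 and 13.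

Step 12. The most likely failure is erosion of configuration at C3, by proton loss from the N-acyliminium ion during hydrolysis or by enolisation of the ring-opened α-aryl aldehyde in the basic borohydride stage; incomplete hydrolysis is the lesser risk. The fallback sets out from 22. Acid-catalysed exchange in methanol (PPTS, MeOH/CH2Cl2, rt) should replace the carbamate by methoxy to give (3S)-7-(benzyloxy)-3-[2,5-bis(benzyloxy)-3,4-dimethoxyphenyl]-2,6,8-trimethoxy-3,4-dihydro-2H-chromene F2. Ionic reduction of this O,O-acetal (Et3SiH, BF3·OEt2, CH2Cl2, −78 °C), in which the exocyclic alkoxy group is the better leaving group and hydride capture at low temperature should beat loss of the C3 proton, gives 25. The fallback comes back at 25 and skips step 13, and no open-chain aldehyde ever meets base.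

Step 8. The most likely failure is slow substitution, because the reacting position is activated by only one coplanar alkoxy group, with acid-induced loss of a benzyl group if the reaction is forced. The fallback sets out from 12. NBS in MeCN should give 1,4-bis(benzyloxy)-5-bromo-2,3-dimethoxybenzene F3; lithium–bromine exchange (n-BuLi, THF, −78 °C; the aryllithium is the species labelled A3) and quench with DMF give the aldehyde. The fallback comes back to the route at 14.

Step 14. The most likely failure is incomplete hydrogenolysis of the two benzyl ethers that are flanked on both sides, together with unselective aerobic oxidation (phenoxyl coupling at the ring A phenol, or a persistent quinhydrone mixture of 26 and 27). The fallback sets out from 25. Non-reductive debenzylation with BCl3 and pentamethylbenzene (CH2Cl2, −78 °C) should give 26, isolated under argon, and one equivalent of Ag2O in Et2O (in place of air) then oxidises only the hydroquinone. The fallback comes back at 27 and makes no compound beyond the list (F0).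

Further compounds

F1 | step 11 | 7-(benzyloxy)-3-[2,5-bis(benzyloxy)-3,4-dimethoxyphenyl]-6,8-dimethoxy-4H-chromene | COc1c(OC)c(OCc2ccccc2)c(C2=COc3c(cc(OC)c(OCc4ccccc4)c3OC)C2)cc1OCc1ccccc1
F2 | step 12 | (3S)-7-(benzyloxy)-3-[2,5-bis(benzyloxy)-3,4-dimethoxyphenyl]-2,6,8-trimethoxy-3,4-dihydro-2H-chromene (both C2 epimers) | COC1Oc2c(OC)c(OCc3ccccc3)c(OC)cc2C[C@H]1c1cc(OCc2ccccc2)c(OC)c(OC)c1OCc1ccccc1
F3 | step 8 | 1,4-bis(benzyloxy)-5-bromo-2,3-dimethoxybenzene | COc1c(OC)c(OCc2ccccc2)c(Br)cc1OCc1ccccc1
F0 | step 14 | none | none
A1 | alternative 1 | 2-[(1S)-1-[2,5-bis(benzyloxy)-3,4-dimethoxyphenyl]-2-[4-(benzyloxy)-3,5-dimethoxy-2-(methoxymethoxy)phenyl]ethyl]-4,4,5,5-tetramethyl-1,3,2-dioxaborolane | COc1c(OC)c(OCc2ccccc2)c([C@H](Cc3cc(OC)c(OCc4ccccc4)c(OC)c3OCOC)B3OC(C)(C)C(C)(C)O3)cc1OCc1ccccc1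
A2 | alternative 1 | 4-(benzyloxy)-1-bromo-3,5-dimethoxy-2-(methoxymethoxy)benzene | COCOc1c(Br)cc(OC)c(OCc2ccccc2)c1OC
A3 | alternative 1 | [2,5-bis(benzyloxy)-3,4-dimethoxyphenyl]lithium | [Li]c1cc(OCc2ccccc2)c(OC)c(OC)c1OCc1ccccc1
A4 | alternative 1 | 2-ethenyl-4,4,5,5-tetramethyl-1,3,2-dioxaborolane (vinylboronic acid pinacol ester) | C=CB1OC(C)(C)C(C)(C)O1
A5 | alternative 2 | cis-fused pterocarpan, (3S,4S) in isoflavan numbering, with 7-benzyloxy-6,8-dimethoxy ring A and 5'-hydroxy-3',4'-dimethoxy ring B tied to C4 through the 2'-oxygen | Oc1cc2c(c(OC)c1OC)O[C@@H]1c3cc(OC)c(OCc4ccccc4)c(OC)c3OC[C@H]21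
A6 | alternative 2 | 7-(benzyloxy)-6,8-dimethoxy-2H-chromene | COc1cc2C=CCOc2c(OC)c1OCc1ccccc1
A7 | alternative 3 | 1-[(3S)-3-[2,5-bis(benzyloxy)-3,4-dimethoxyphenyl]-7-hydroxy-6-methoxy-3,4-dihydro-2H-chromen-8-yl]ethan-1-one | COc1c(OC)c(OCc2ccccc2)c([C@H]3COc4c(cc(OC)c(O)c4C(C)=O)C3)cc1OCc1ccccc1
A8 | alternative 3 | 4-{(2S)-2-[2,5-bis(benzyloxy)-3,4-dimethoxyphenyl]-3-(4-methoxyfuran-2-yl)propoxy}but-3-yn-2-one | COc1c(OC)c(OCc2ccccc2)c([C@H](Cc2cc(OC)co2)COC#CC(C)=O)cc1OCc1ccccc1
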